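## Structural features

Bisdehydroneotuberostemonine (28) is built on a pyrrole (ring A) that shares its N–C(α) bond with an azepane (ring B) and its C(α)–C(β) bond with a cyclohexane (ring C). The core numbering used below is C-1 and C-2 for the pyrrole CH carbons (C-2 next to nitrogen), N-3, C-4 to C-7 for the four azepane methylenes, C-7a for the azepane methine, C-8 (ethyl), C-9 (oxygen), C-10 (pyrrolylic CH), and C-10a/C-10b for the fused pyrrole β- and α-carbons. An α-methyl-γ-butyrolactone (ring D) is cis-fused to ring C through O–C-9 and C–C-10, and a second α-methyl-γ-butyrolactone (ring E) hangs by its γ-carbon on C-2. Five contiguous stereocentres run C-7a (R), C-8 (R), C-9 (R), C-10 (S) and the ring D methyl carbon (S). The ethyl group is trans to C-7 and cis to both the C-9 oxygen and the C-10 branch, and the ring D methyl sits on the concave face, cis to the C-10–C-10a bond. Ring E carries two further centres (S at the carbinol carbon, S at the methyl carbon, 1,3-cis) that the flat pyrrole insulates from the core. The fragile sites are the electron-rich pyrrole (acid, oxidants), the pyrrolyl C–O bond of ring E (ionisation to an azafulvenium ion, hydrogenolysis) and the two lactone α-centres, of which the concave ring D methyl is probably the less stable epimer. The real difficulty is the stereopentad around rings C and D, together with the absolute configuration of ring E, which has no relay from the core. The key step exploits the fact that N-3 is bonded to both pyrrole α-carbons (C-2 and C-10b) and, through C-4 to C-7, to C-7a, which is itself attached to C-10b. A ring C ketone at C-10b with an acetaldehyde arm on C-10a is therefore a 1,4-dicarbonyl that one nitrogen at the end of the butyl chain on C-7a can close into rings A and B together.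

## Logic of the disconnections

28 from 27: the two C–H bonds made at the exocyclic C=C of ring E are removed, so the ring E methyl centre becomes a methylene. This deletes one stereocentre and lets the carbinol centre of ring E direct it. The forward hydrogenation must add to the ring E face opposite the pyrrolyl group and must not cleave the pyrrolyl C–O bond.

27 from 24 and 25: the bond between the ring E carbinol carbon and its CH2 neighbour is cut, together with the acyl–oxygen bond of ring E. All of ring E then comes from one purchasable C4 unit and the core keeps only a formyl group. Because the core centres are too remote to bias the aldehyde faces, the forward allylation must be catalyst-controlled (Si-face attack).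

24 from 22: the C-2–CHO bond is cut. The formyl carbon is an electrophilic one-carbon unit, and the forward step must select the free α-position C-2 over C-1 and leave ring D alone.

22 from 20: the acyl–oxygen bond of ring D and the C-9–H bond are cut, giving a keto ester. C-9 is then set by hydride reduction of a ring ketone. The hydride must arrive along the equatorial line so that the alkoxide is axial, cis to the ester branch, and can close ring D.

20 from 15 and 17 (17 from 16): the C-10–CH(CH3) bond is cut. C-10 is the doubly activated α-carbon of 15 and the methyl centre is bought with 16. The forward step needs C-alkylation at C-10 with clean inversion and a thermodynamic preference for the 8,10-cis ketone.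

15 from 14: the C-9 carbonyl is masked as a dioxolane so that it stays inert while another ring carbonyl is used for the pyrrole. The forward hydrolysis must be mild enough for the pyrrole.

14 from 11: both N–C(α) bonds of ring A (N-3–C-2 and N-3–C-10b) are cut, which opens rings A and B at once. What remains is one cyclohexanone carrying an acetaldehyde arm and an azidobutyl chain. The nitrogen must condense with the ring ketone intramolecularly before it cross-links aldehydes, and the C-7a configuration must survive.

11 from 9, and 9 from 8: the aldehyde comes from cleavage of a terminal C=C, and the C–N bond from displacement of a primary chloride. Placing the azide after the enolate chemistry keeps it away from the amide base. Ozone and the ozonide reductant must leave the azide untouched.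

8 from 5 and 6: the bond between the ketone α′-carbon (spiro C-9, the future C-10a) and the allyl CH2 is cut. The forward step requires kinetic enolisation at the CH2 and not at the tertiary α-carbon.

5 from 1, 2 and 3: the ethyl–ring and butyl–ring bonds are cut across the enone C=C. This is the only asymmetric event of the core, and every other core centre derives from it. It demands high face selectivity and a zinc enolate that a primary iodide can alkylate anti to the new ethyl group.

## Other disconnections considered

Alternative 1: the bond between the ring D methyl carbon and C-10 is cut. The forward step decomposes the 2-diazopropanoate A2 of the C-9 alcohol (tert-butyl ester on C-2) with Rh2(O2CCPh3)4, and the carbenoid inserts into the cis C-10–H bond to give A1.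
- In its favour: the cis fusion is fixed by geometry, C-10 is created with retention, and no reactive triflate or base equilibration is needed. On these points it is the equal of, or better than, the chosen plan.
- Against it: α-alkyl carbenoids are prone to a 1,2-hydride shift to the acrylate, the tertiary C-8–H is also within reach, and the pyrrole π-system can trap the carbenoid. The methyl centre would be set by the insertion transition state with no clear bias toward the concave face, whereas the chosen plan imports it from 16 by SN2.
- Step economy: reduction, acylation and diazo transfer precede the insertion, and the C-2 ester needs a redox adjustment before ring E. The route would probably be two or three steps longer.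

Alternative 2: the C-10–C-10a bond is cut. Sc(OTf)3 activates the butenolide of A4 and the pyrrole β-carbon adds 6-exo to its β-carbon; α-protonation gives A3, which has the same structure as 22.
- In its favour: ring C, C-10 and the methyl centre form in one catalytic step, the cis fusion is enforced, protonation on the convex face places the methyl on the concave face as required, and the endgame is shared. In bond-forming economy of the ring D region it is better than the chosen plan.
- Against it: A4 must carry C-7a, C-8 and C-9 on an open chain, without the ring template that the chosen plan uses for all three. The free pyrrole α-position is the more nucleophilic site and can react intermolecularly, and an α-methylbutenolide is a weak acceptor.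
- Overall the saving in the late steps is likely to be repaid in the synthesis of A4.

Alternative 3: the C-7a–C-8 bond is cut. A chiral N-triflylphosphoramide ionises the racemic carbinol A6 to an azafulvenium ion that the ketone enol captures, giving A5.
- In its favour: a flat racemic precursor is funnelled to one enantiomer, two stereocentres are set in the ring-forming step, and azide and ozone are avoided. The chosen key step sets no stereocentre, so on these points the alternative is better.
- Against it: the enantiocontrol rests on ion pairing with a seven-membered cyclic azafulvenium ion and an unactivated ketone enol. The C-2 ester disfavours ionisation and may be cleaved by the strong acid, and the more stable enol (toward the pyrrolylic CH2) is unproductive.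
- The chosen plan takes its absolute configuration from a well-established copper-catalysed conjugate addition. The later steps would be about equal in number, since the ester must still be brought to the aldehyde level.

Key step: step 5

Remarks on the chemistry:
- The key-step precursor 11 and product 14 both carry the target's R configuration at the ethyl carbon and at the azepane methine, so no structure needed correction.
- Compared with the obvious order, the azide is introduced after the enolate allylation, and the ozonide is reduced with a sulfide and not a phosphine, so the azide first meets phosphorus in step 5.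
- Assumption: the copper–(S,R,R)-phosphoramidite catalyst is taken to attack enone 1 with the topicity it shows on cyclohex-2-enone (S product there, 6R here because the ketal carbon outranks the carbonyl-side carbon). The mirror-image ligand would be used if the sense were reversed.
- Assumption: in step 11 the ligand enantiomer is the one that directs Si-face attack on the aldehyde.

## Route

Step 1
Reactants: 1 1,4-dioxaspiro[4.5]dec-6-en-8-one; 2 diethylzinc; 3 1-chloro-4-iodobutane
Product: 5 (6R,7R)-7-(4-chlorobutyl)-6-ethyl-1,4-dioxaspiro[4.5]decan-8-one, via ethylzinc enolate 4 (not isolated)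
Conditions: Cu(OTf)2 (2 mol %), (S,R,R)-BINOL bis(1-phenylethyl)amine phosphoramidite (4 mol %), Et2Zn, toluene, −30 °C; then 3, (Me2N)3PO, 0 °C → rt; aq. NH4Cl
Reagents that add atoms: diethylzinc (2), CC[Zn]CC; 1-chloro-4-iodobutane (3), ClCCCCI
Why: Copper-catalysed asymmetric conjugate addition places the ethyl group on the enone β-carbon under ligand control (6R); the zinc enolate 4 is then alkylated at the carbon–iodine end of 3 (iodide far more reactive than chloride) anti to the new ethyl group, giving the 6,7-trans ketone (tandem conjugate addition–enolate alkylation).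

Step 2
Reactants: 5 (6R,7R)-7-(4-chlorobutyl)-6-ethyl-1,4-dioxaspiro[4.5]decan-8-one; 6 allyl bromide
Product: 8 (6R,7R)-7-(4-chlorobutyl)-6-ethyl-9-(prop-2-en-1-yl)-1,4-dioxaspiro[4.5]decan-8-one (C-9 epimers), via lithium enolate 7 (not isolated)
Conditions: LiN(i-Pr)2, THF, −78 °C; 6, DMPU, −78 → −30 °C
Reagents that add atoms: allyl bromide (6), C=CCBr
Why: Kinetic deprotonation occurs at the unhindered CH2 and not at the tertiary C-7–H, and the enolate is C-allylated; the C-9 configuration is irrelevant because this carbon becomes sp2 in step 5, and the primary chloride is inert at this temperature.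

Step 3
Reactants: 8 (6R,7R)-7-(4-chlorobutyl)-6-ethyl-9-(prop-2-en-1-yl)-1,4-dioxaspiro[4.5]decan-8-one
Product: 9 (6R,7R)-7-(4-azidobutyl)-6-ethyl-9-(prop-2-en-1-yl)-1,4-dioxaspiro[4.5]decan-8-one (C-9 epimers)
Conditions: NaN3, NaI (cat.), DMF, 60 °C
Reagents that add atoms: sodium azide, [Na+].[N-]=[N+]=[N-]
Why: SN2 displacement of the primary chloride with iodide catalysis; the only base-sensitive centre that matters (C-7) already has the favoured trans, diequatorial arrangement.

Step 4
Reactants: 9 (6R,7R)-7-(4-azidobutyl)-6-ethyl-9-(prop-2-en-1-yl)-1,4-dioxaspiro[4.5]decan-8-one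
Product: 11 (6R,7R)-7-(4-azidobutyl)-6-ethyl-9-(2-oxoethyl)-1,4-dioxaspiro[4.5]decan-8-one (C-9 epimers), via secondary ozonide 10 (not isolated)
Conditions: O3, CH2Cl2, −78 °C; then Me2S, −78 °C → rt; used crude
Reagents that add atoms: ozone, [O-][O+]=O
Why: Ozonolysis cleaves only the terminal alkene, since alkyl azide, ketal and ketone are inert to ozone at −78 °C; the sulfide reduces the ozonide without touching the azide, which a phosphine would not.

Step 5
Reactants: 11 (6R,7R)-7-(4-azidobutyl)-6-ethyl-9-(2-oxoethyl)-1,4-dioxaspiro[4.5]decan-8-one
Product: 14 (7aR,8R)-8-ethyl-4,5,6,7,7a,8-hexahydro-10H-spiro[azepino[3,2,1-hi]indole-9,2'-[1,3]dioxolane], via iminophosphorane 12 (not isolated), via cyclic imine 13 (not isolated)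
Conditions: PPh3 (1.2 equiv), THF (0.02 M), rt → 50 °C; then AcOH, 60 °C
Reagents that add atoms: none
Why: PPh3 adds to the terminal azide nitrogen and loses N2 to give iminophosphorane 12 (Staudinger reaction), which undergoes an intramolecular aza-Wittig reaction with the ring ketone to the seven-membered imine 13; any amine formed by adventitious water condenses at the same carbonyl. The imine nitrogen then adds to the pendant aldehyde, and loss of the C-9 proton and of water under AcOH aromatises the five-membered ring. The closest known reaction type is the Paal–Knorr pyrrole synthesis from a 1,4-dicarbonyl and a primary amine released from an azide by a phosphine. Ring B closes 7-exo-trig at the ketone carbonyl and ring A closes 5-exo-trig at the aldehyde carbonyl. No stereocentre is created: the two C-9 epimers converge because that carbon becomes aromatic, the ethyl centre is not enolisable, and the methine next to the imine has the trans arrangement that is also favoured at equilibrium. The selectivity required is intramolecular condensation at the ketone ahead of intermolecular imine formation at aldehydes. It is secured by the four-carbon tether, by moderate dilution, and by the reversibility of imine formation under AcOH, with the aromatic pyrrole as the only irreversible exit. The dioxolane should survive warm AcOH in the absence of added water.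

Step 6
Reactants: 14 (7aR,8R)-8-ethyl-4,5,6,7,7a,8-hexahydro-10H-spiro[azepino[3,2,1-hi]indole-9,2'-[1,3]dioxolane]
Product: 15 (7aR,8R)-8-ethyl-4,5,6,7,7a,8-hexahydroazepino[3,2,1-hi]indol-9(10H)-one
Conditions: 1 M aq. HCl, THF, 0 °C → rt; used promptly
Reagents that add atoms: water, O
Why: Acid-catalysed ketal hydrolysis; dilute acid at low temperature should spare the trialkylpyrrole, C-7a cannot enolise, and C-8 keeps its ethyl group equatorial and trans to C-7.

Step 7
Reactants: 16 methyl (S)-lactate
Product: 17 methyl (S)-2-(trifluoromethanesulfonyloxy)propanoate
Conditions: Tf2O, 2,6-lutidine, CH2Cl2, −78 → 0 °C; used at once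
Reagents that add atoms: triflic anhydride, O=S(=O)(C(F)(F)F)OS(=O)(=O)C(F)(F)F
Why: O-sulfonylation of the secondary alcohol does not touch the stereocentre, so the S configuration is kept.

Step 8
Reactants: 15 (7aR,8R)-8-ethyl-4,5,6,7,7a,8-hexahydroazepino[3,2,1-hi]indol-9(10H)-one; 17 methyl (S)-2-(trifluoromethanesulfonyloxy)propanoate
Product: 20 methyl (2S)-2-[(7aR,8R,10S)-8-ethyl-9-oxo-4,5,6,7,7a,8,9,10-octahydroazepino[3,2,1-hi]indol-10-yl]propanoate, via lithium enolate 18 (not isolated), via C-10 epimer mixture 19 (not isolated)
Conditions: LiN(SiMe3)2, THF, −78 °C; 17, −78 → −20 °C; aq. NH4Cl; crude, DBU (0.2 equiv), CH2Cl2, rt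
Reagents that add atoms: methyl (S)-2-(trifluoromethanesulfonyloxy)propanoate (17), C[C@H](OS(=O)(=O)C(F)(F)F)C(=O)OC
Why: The base removes a proton from C-10, which is both α to the ketone and pyrrolylic, and the enolate carbon displaces triflate with inversion (SN2), which gives the S propanoate centre because the priority order changes. DBU then equilibrates only the doubly activated C-10 to the isomer with the branch pseudo-equatorial and cis to the ethyl group, while the far less acidic ester α-carbon is untouched.

Step 9
Reactants: 20 methyl (2S)-2-[(7aR,8R,10S)-8-ethyl-9-oxo-4,5,6,7,7a,8,9,10-octahydroazepino[3,2,1-hi]indol-10-yl]propanoate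
Product: 22 tetracyclic lactone (7aR,8R,9R,10S; ring D methyl carbon S; C-2 unsubstituted), via lithium alkoxide 21 (not isolated)
Conditions: LiBH(s-Bu)3, THF, −78 → 0 °C; aq. NH4Cl
Reagents that add atoms: none
Why: The bulky hydride attacks the ketone along the equatorial line and gives the axial alkoxide, cis to both equatorial neighbours (9R); the alkoxide closes onto the methyl ester (5-exo-trig) and expels methoxide, forming the cis-fused lactone (diastereoselective reduction–lactonisation).

Step 10
Reactants: 22 tetracyclic lactone (C-2 unsubstituted)
Product: 24 tetracyclic lactone 2-carbaldehyde, via iminium salt 23 (not isolated)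
Conditions: POCl3, DMF, CH2Cl2, 0 °C → rt; then aq. NaOAc
Reagents that add atoms: N,N-dimethylformamide, CN(C)C=O; water, O
Why: Vilsmeier–Haack formylation attacks the only free pyrrole α-position (C-2), which is more nucleophilic than C-1; buffered hydrolysis of the iminium salt leaves ring D and its α-centre alone.

Step 11
Reactants: 24 tetracyclic lactone 2-carbaldehyde; 25 ethyl 2-(bromomethyl)acrylate
Product: 27 2-[(2S)-4-methylidene-5-oxooxolan-2-yl] tetracyclic lactone, via silyl ether 26 (not isolated)
Conditions: CrCl2 (10 mol %), carbazole-bridged bis(oxazoline) ligand (12 mol %), Mn, Me3SiCl, i-Pr2NEt (cat.), THF, rt; then Bu4NF, THF, 0 °C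
Reagents that add atoms: ethyl 2-(bromomethyl)acrylate (25), C=C(CBr)C(=O)OCC
Why: In this catalytic asymmetric Nozaki–Hiyama–Kishi allylation, the allyl species on ligand-bound trivalent chromium adds to the Si face of the aldehyde through a six-membered transition state; Mn returns the metal to divalent chromium and Me3SiCl frees it as silyl ether 26. Fluoride unmasks the alkoxide, which closes onto the acrylate ester (5-exo-trig). The core centres are too remote to interfere, so the new S centre is catalyst-controlled.

Step 12
Reactants: 27 2-[(2S)-4-methylidene-5-oxooxolan-2-yl] tetracyclic lactone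
Product: 28 bisdehydroneotuberostemonine
Conditions: H2 (1 atm), Pd/C (5 %), EtOAc, rt, stopped at full conversion
Reagents that add atoms: none
Why: Heterogeneous hydrogenation adds H2 to the exocyclic alkene from the ring E face opposite the pyrrolyl substituent, which gives the 1,3-cis lactone (S methyl centre); neutral solvent and low pressure are chosen to spare the pyrrolyl C–O bond and the pyrrole.

## Compound list

1 | 1,4-dioxaspiro[4.5]dec-6-en-8-one | O=C1C=CC2(CC1)OCCO2 | starting material
2 | diethylzinc | CC[Zn]CC | starting material
3 | 1-chloro-4-iodobutane | ClCCCCI | starting material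
4 | ethylzinc (6R)-6-ethyl-1,4-dioxaspiro[4.5]dec-7-en-8-olate | CC[C@H]1C2(OCCO2)CCC(O[Zn]CC)=C1 | intermediate
5 | (6R,7R)-7-(4-chlorobutyl)-6-ethyl-1,4-dioxaspiro[4.5]decan-8-one | CC[C@H]1C2(OCCO2)CCC(=O)[C@@H]1CCCCCl | intermediate
6 | allyl bromide | C=CCBr | starting material
7 | lithium (6R,7R)-7-(4-chlorobutyl)-6-ethyl-1,4-dioxaspiro[4.5]dec-8-en-8-olate | CC[C@H]1C2(OCCO2)CC=C(O[Li])[C@@H]1CCCCCl | intermediate
8 | (6R,7R)-7-(4-chlorobutyl)-6-ethyl-9-(prop-2-en-1-yl)-1,4-dioxaspiro[4.5]decan-8-one, C-9 epimers | CC[C@H]1C2(OCCO2)CC(CC=C)C(=O)[C@@H]1CCCCCl | intermediate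
9 | (6R,7R)-7-(4-azidobutyl)-6-ethyl-9-(prop-2-en-1-yl)-1,4-dioxaspiro[4.5]decan-8-one, C-9 epimers | CC[C@H]1C2(OCCO2)CC(CC=C)C(=O)[C@@H]1CCCCN=[N+]=[N-] | intermediate
10 | secondary ozonide of 9 (1,2,4-trioxolan-3-ylmethyl group on C-9) | CC[C@H]1C2(OCCO2)CC(CC3OCOO3)C(=O)[C@@H]1CCCCN=[N+]=[N-] | intermediate
11 | (6R,7R)-7-(4-azidobutyl)-6-ethyl-9-(2-oxoethyl)-1,4-dioxaspiro[4.5]decan-8-one, C-9 epimers | CC[C@H]1C2(OCCO2)CC(CC=O)C(=O)[C@@H]1CCCCN=[N+]=[N-] | intermediate
12 | iminophosphorane of 11 (N=PPh3 in place of N3) | CC[C@H]1C2(OCCO2)CC(CC=O)C(=O)[C@@H]1CCCCN=P(c1ccccc1)(c1ccccc1)c1ccccc1 | intermediate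
13 | seven-membered cyclic imine (C=N at the former ring ketone, aldehyde arm intact) | CC[C@H]1C2(OCCO2)CC(CC=O)C3=NCCCC[C@H]13 | intermediate
14 | (7aR,8R)-8-ethyl-4,5,6,7,7a,8-hexahydro-10H-spiro[azepino[3,2,1-hi]indole-9,2'-[1,3]dioxolane] | CC[C@H]1C2(OCCO2)Cc2ccn3c2[C@@H]1CCCC3 | intermediate
15 | (7aR,8R)-8-ethyl-4,5,6,7,7a,8-hexahydroazepino[3,2,1-hi]indol-9(10H)-one | CC[C@H]1C(=O)Cc2ccn3c2[C@@H]1CCCC3 | intermediate
16 | methyl (S)-lactate | C[C@H](O)C(=O)OC | starting material
17 | methyl (S)-2-(trifluoromethanesulfonyloxy)propanoate | C[C@H](OS(=O)(=O)C(F)(F)F)C(=O)OC | intermediate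
18 | lithium enolate of 15 (C-9–C-10 enolate) | CC[C@H]1C(O[Li])=Cc2ccn3c2[C@@H]1CCCC3 | intermediate
19 | methyl (2S)-2-[(7aR,8R)-8-ethyl-9-oxo-octahydroazepino[3,2,1-hi]indol-10-yl]propanoate, C-10 epimers | CC[C@H]1C(=O)C([C@H](C)C(=O)OC)c2ccn3c2[C@@H]1CCCC3 | intermediate
20 | methyl (2S)-2-[(7aR,8R,10S)-8-ethyl-9-oxo-4,5,6,7,7a,8,9,10-octahydroazepino[3,2,1-hi]indol-10-yl]propanoate | CC[C@H]1C(=O)[C@@H]([C@H](C)C(=O)OC)c2ccn3c2[C@@H]1CCCC3 | intermediate
21 | lithium (7aR,8R,9R,10S)-9-alkoxide of 20 (axial O, cis to ethyl and to the ester branch) | CC[C@H]1[C@@H](O[Li])[C@@H]([C@H](C)C(=O)OC)c2ccn3c2[C@@H]1CCCC3 | intermediate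
22 | tetracyclic lactone: (7aR,8R,9R,10S) core with cis-fused (S)-α-methyl-γ-butyrolactone, C-2 unsubstituted | CC[C@H]1[C@H]2OC(=O)[C@@H](C)[C@H]2c2ccn3c2[C@@H]1CCCC3 | intermediate
23 | C-2 dimethyliminium dichlorophosphate of 22 | CC[C@H]1[C@H]2OC(=O)[C@@H](C)[C@H]2c2cc(C=[N+](C)C)n3c2[C@@H]1CCCC3.[O-]P(=O)(Cl)Cl | intermediate
24 | tetracyclic lactone 2-carbaldehyde | CC[C@H]1[C@H]2OC(=O)[C@@H](C)[C@H]2c2cc(C=O)n3c2[C@@H]1CCCC3 | intermediate
25 | ethyl 2-(bromomethyl)acrylate | C=C(CBr)C(=O)OCC | starting material
26 | ethyl (4S)-2-methylidene-4-(trimethylsilyloxy)-4-(tetracyclic lactone-2-yl)butanoate | CC[C@H]1[C@H]2OC(=O)[C@@H](C)[C@H]2c2cc([C@@H](O[Si](C)(C)C)CC(=C)C(=O)OCC)n3c2[C@@H]1CCCC3 | intermediate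
27 | 2-[(2S)-4-methylidene-5-oxooxolan-2-yl] tetracyclic lactone | CC[C@H]1[C@H]2OC(=O)[C@@H](C)[C@H]2c2cc([C@@H]3CC(=C)C(=O)O3)n3c2[C@@H]1CCCC3 | intermediate
28 | bisdehydroneotuberostemonine, ring E (2S,4S)-4-methyl-5-oxooxolan-2-yl at C-2 | CC[C@H]1[C@H]2OC(=O)[C@@H](C)[C@H]2c2cc([C@@H]3C[C@H](C)C(=O)O3)n3c2[C@@H]1CCCC3 | target

## Step count and least certain steps

Total: 12 steps. Longest linear sequence: 11 steps (steps 1–6 and 8–12 from 1); step 7 is a one-step side branch.

Step 5 (key step). The phosphorus imine may condense with aldehydes of other molecules faster than it closes onto the hindered ring ketone, leading to oligomerisation. The methine next to the transient imine may also epimerise through the enamine, and the ketal may be lost in warm acid. The fallback sets out from 8 and rejoins the route at 14, building the pyrrole first and the azepane second. Ozonolysis of 8 (O3; Me2S) would give the chloro keto aldehyde F1. A Paal–Knorr condensation with NH4OAc in AcOH would give the N-unsubstituted pyrrole F2. Deprotonation with NaH in DMF (NaI cat.) would then close ring B by intramolecular N-alkylation (7-exo-tet) to 14.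

Step 1. The zinc enolate is a weak nucleophile toward an unactivated primary iodide, so protonation without alkylation, or enolate equilibration with loss of the trans relationship, may compete. The face selectivity on a ketal-substituted enone may also be lower than on simple enones. The fallback sets out from 1 and rejoins at 5. The conjugate addition is run in the same way, but the enolate is silylated (Me3SiOTf) and isolated as the trimethylsilyl enol ether F3. MeLi in THF then releases the lithium enolate F4, which is far more reactive and is alkylated by 3 in THF/DMPU to give 5.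

Step 8. O-alkylation or elimination of the very reactive secondary triflate may outrun C-alkylation. The equilibrium at C-10 may also favour the cis isomer less than expected, because the pseudo-equatorial branch lies close to the C-1 hydrogen. The fallback sets out from 15 and rejoins at 22.
- Enolate 18 is alkylated with methyl bromoacetate, a primary electrophile that cannot eliminate, and equilibrated with DBU to the keto ester F5.
- LiBH(s-Bu)3 gives the cis-fused lactone without the methyl group, F6.
- LiN(i-Pr)2 forms its lithium enolate F7, and MeI methylates it on the convex face to the epimeric methyl lactone F8.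
- A second deprotonation to the lithium enolate F9, followed by kinetic protonation on the convex face with 2,6-di-tert-butylphenol, places the methyl on the concave face and gives 22.

Step 11. A pyrrole-2-carbaldehyde is a vinylogous formamide, so the addition may be slow and the enantioselectivity may erode. The pyrrolyl carbinol may also ionise during desilylation. The fallback sets out from 22 and rejoins at 28, and it also replaces steps 10 and 12. Friedel–Crafts acylation of C-2 with (S)-methylsuccinic anhydride (AlCl3, CH2Cl2, 0 °C), at the less hindered carbonyl, would give the keto acid F10, which already carries the S methyl centre. Catalyst-controlled reduction of the ketone (RuCl(p-cymene)(TsDPEN), HCO2H/Et3N, or a Corey–Bakshi–Shibata reduction) would give the hydroxy acid F11, which lactonises to 28.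

Step 12. Hydrogenolysis of the pyrrolyl C–O bond, migration of the double bond into the ring to give a butenolide, or insufficient face selectivity may occur on the metal surface. The fallback sets out from 27 and rejoins at 28. Conjugate reduction with LiBH(s-Bu)3 in THF at −78 °C would give the lactone lithium enolate F12. Kinetic protonation on the face opposite the pyrrolyl group with a hindered phenol then delivers the cis methyl lactone 28 without a metal surface.

## Further compounds

F1 | step 5 | (6R,7R)-7-(4-chlorobutyl)-6-ethyl-9-(2-oxoethyl)-1,4-dioxaspiro[4.5]decan-8-one, C-9 epimers | CC[C@H]1C2(OCCO2)CC(CC=O)C(=O)[C@@H]1CCCCCl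
F2 | step 5 | N-unsubstituted pyrrole ketal with 4-chlorobutyl chain on the methine | CC[C@H]1C2(OCCO2)Cc2cc[nH]c2[C@@H]1CCCCCl
F3 | step 1 | (6R)-6-ethyl-8-(trimethylsilyloxy)-1,4-dioxaspiro[4.5]dec-7-ene | CC[C@H]1C2(OCCO2)CCC(O[Si](C)(C)C)=C1
F4 | step 1 | lithium (6R)-6-ethyl-1,4-dioxaspiro[4.5]dec-7-en-8-olate | CC[C@H]1C2(OCCO2)CCC(O[Li])=C1
F5 | step 8 | methyl 2-[(7aR,8R,10S)-8-ethyl-9-oxo-octahydroazepino[3,2,1-hi]indol-10-yl]acetate | CC[C@H]1C(=O)[C@@H](CC(=O)OC)c2ccn3c2[C@@H]1CCCC3
F6 | step 8 | tetracyclic lactone lacking the ring D methyl | CC[C@H]1[C@H]2OC(=O)C[C@H]2c2ccn3c2[C@@H]1CCCC3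
F7 | step 8 | lithium enolate of F6 | CC[C@H]1[C@H]2OC(O[Li])=C[C@H]2c2ccn3c2[C@@H]1CCCC3
F8 | step 8 | tetracyclic lactone with the ring D methyl on the convex face (R methyl carbon) | CC[C@H]1[C@H]2OC(=O)[C@H](C)[C@H]2c2ccn3c2[C@@H]1CCCC3
F9 | step 8 | lithium enolate of F8 | CC[C@H]1[C@H]2OC(O[Li])=C(C)[C@H]2c2ccn3c2[C@@H]1CCCC3
F10 | step 11 | (2S)-2-methyl-4-oxo-4-(tetracyclic lactone-2-yl)butanoic acid | CC[C@H]1[C@H]2OC(=O)[C@@H](C)[C@H]2c2cc(C(=O)C[C@H](C)C(=O)O)n3c2[C@@H]1CCCC3
F11 | step 11 | (2S,4S)-4-hydroxy-2-methyl-4-(tetracyclic lactone-2-yl)butanoic acid | CC[C@H]1[C@H]2OC(=O)[C@@H](C)[C@H]2c2cc([C@@H](O)C[C@H](C)C(=O)O)n3c2[C@@H]1CCCC3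
F12 | step 12 | lithium enolate of ring E (from conjugate reduction of 27) | CC[C@H]1[C@H]2OC(=O)[C@@H](C)[C@H]2c2cc([C@@H]3CC(C)=C(O[Li])O3)n3c2[C@@H]1CCCC3
A1 | alternative 1 | tetracyclic lactone with tert-butyl ester on C-2 | CC[C@H]1[C@H]2OC(=O)[C@@H](C)[C@H]2c2cc(C(=O)OC(C)(C)C)n3c2[C@@H]1CCCC3
A2 | alternative 1 | 2-diazopropanoate of the (9S)-alcohol of the tricyclic tert-butyl ester | CC[C@H]1[C@@H](OC(=O)C(C)=[N+]=[N-])Cc2cc(C(=O)OC(C)(C)C)n3c2[C@@H]1CCCC3
A3 | alternative 2 | tetracyclic core lacking ring E (same structure as 22) | CC[C@H]1[C@H]2OC(=O)[C@@H](C)[C@H]2c2ccn3c2[C@@H]1CCCC3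
A4 | alternative 2 | pyrroloazepine with a 1-(4-methyl-5-oxo-2,5-dihydrofuran-2-yl)propyl chain on the methine | CC[C@@H]([C@H]1OC(=O)C(C)=C1)[C@H]1CCCCn2cccc12
A5 | alternative 3 | tricyclic ketone with tert-butyl ester on C-2, ethyl trans to C-7 | CC[C@H]1C(=O)Cc2cc(C(=O)OC(C)(C)C)n3c2[C@@H]1CCCC3
A6 | alternative 3 | racemic pyrroloazepine carbinol with a 2-oxopentyl chain on the pyrrole β-carbon | CCCC(=O)Cc1cc(C(=O)OC(C)(C)C)n2CCCCC(O)c12
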